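Cuts: the three O-benzyl bonds and the C8 O-methyl bond. Then C5-C6, C7-C8 and C8-C8a of ring A together (alkenylcarbene complex + ynol ether + one CO ligand). Then Cr=C5 (acyl chloride + Na2Cr(CO)5), and last O1-C8a, C2-C3 and C4a=C8a of ring C (aroyl chloride + acetoacetate + formamide acetal).
Enabling feature: in ring A the C5 methoxy group and the C8 oxygen stand 1,4 to each other, and C6-H and C7-O fill the side between them. The opposite edge C4a=C8a is also the C3=C2 alkene of the 4-pyranone ring C, so ring A is a hydroquinone monoether made from C8a/C4a/C5 (alkenylcarbene), C6/C7 (alkyne) and C8 (CO).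
Forward order: ring B is bought as 4-O-methylgallic acid, ring C is closed onto it by acylation of an enaminone anion and acid cyclisation, and ring A is annulated last.
The ring A oxygens arrive already differentiated (C5-OMe from the carbene, C7-OBn from the ynol ether, C8-OH from CO), so one methylation and one hydrogenolysis finish the route.
Stereochemistry: the target has no stereocentre and no configurable double bond, so nothing has to be set.

Key step: step 10

Remark: bicyclic compounds carry flavone numbering. In the monocyclic pyranones, ring atoms C2, C3, C4, C5, C6 become flavone C8a, C4a, C4, C3, C2. The push-pull enaminones are drawn without alkene geometry because rotation about that bond is fast.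

Step 1
Reactants: 1 3,5-dihydroxy-4-methoxybenzoic acid
Product: 2 benzyl 3,5-bis(benzyloxy)-4-methoxybenzoate
Conditions: BnBr (3.5 equiv), K2CO3, DMF, 60 °C
Reagents that add atoms: benzyl bromide, BrCc1ccccc1
Why: Exhaustive Williamson alkylation, in which K2CO3 deprotonates both phenols and the carboxylic acid, all three oxygens are benzylated and no selectivity is called for.

Step 2
Reactants: 2 benzyl 3,5-bis(benzyloxy)-4-methoxybenzoate
Product: 3 3,5-bis(benzyloxy)-4-methoxybenzoic acid
Conditions: NaOH, THF/MeOH/H2O, 50 °C; then 1 M HCl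
Reagents that add atoms: sodium hydroxide, [Na+].[OH-]
Why: Saponification attacks only the ester carbonyl, aryl benzyl and aryl methyl ethers being inert to hydroxide, and acidification precipitates the acid.

Step 3
Reactants: 3 3,5-bis(benzyloxy)-4-methoxybenzoic acid
Product: 4 3,5-bis(benzyloxy)-4-methoxybenzoyl chloride
Conditions: (COCl)2, DMF (cat.), CH2Cl2, 0 °C to rt
Reagents that add atoms: oxalyl chloride, O=C(Cl)C(=O)Cl
Why: Acid chloride formation through the Vilsmeier-type chloroiminium species runs cold and without strong acid, so the three ethers are not touched.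

Step 4
Reactants: 5 tert-butyl acetoacetate; 6 N,N-dimethylformamide dimethyl acetal
Product: 7 tert-butyl 2-[(dimethylamino)methylidene]-3-oxobutanoate
Conditions: toluene, rt to 50 °C, methanol removed
Reagents that add atoms: none
Why: Condensation of the active methylene group of a β-keto ester with an amide acetal (enaminone formation) blocks that carbon, installs the future C8a as a CH bearing a leaving group, and leaves the acetyl CH3 as the only acidic site.

Step 5
Reactants: 4 3,5-bis(benzyloxy)-4-methoxybenzoyl chloride; 7 tert-butyl 2-[(dimethylamino)methylidene]-3-oxobutanoate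
Product: 9 tert-butyl 6-[3,5-bis(benzyloxy)-4-methoxyphenyl]-4-oxo-4H-pyran-3-carboxylate, via acylated enaminone 8 (not isolated)
Conditions: LiN(SiMe3)2 (2.3 equiv), THF, −78 °C, 4 and 7 added together; then 1 M HCl, Et2O, 0 °C to rt
Reagents that add atoms: none
Why: Claisen-type C-acylation of the enaminone anion, in which the amide base removes an acetyl proton (a second equivalent is taken up by the more acidic 8), the aroyl chloride acylates that carbon, and on acidification the aryl-side enol oxygen displaces dimethylamine by addition-elimination to close the 4-pyranone, a sequence established for 3-alkoxycarbonyl-4-pyranones.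

Step 6
Reactants: 9 tert-butyl 6-[3,5-bis(benzyloxy)-4-methoxyphenyl]-4-oxo-4H-pyran-3-carboxylate
Product: 10 6-[3,5-bis(benzyloxy)-4-methoxyphenyl]-4-oxo-4H-pyran-3-carboxylic acid
Conditions: CF3CO2H/CH2Cl2 (1:2), 0 °C to rt
Reagents that add atoms: none
Why: Acidolysis of the tert-butyl ester with loss of isobutene frees the acid without hydroxide, which would open the activated pyranone at C2, and short exposure in the cold spares the aryl benzyl ethers.

Step 7
Reactants: 10 6-[3,5-bis(benzyloxy)-4-methoxyphenyl]-4-oxo-4H-pyran-3-carboxylic acid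
Product: 11 6-[3,5-bis(benzyloxy)-4-methoxyphenyl]-4-oxo-4H-pyran-3-carbonyl chloride
Conditions: (COCl)2, DMF (cat.), CH2Cl2, 0 °C to rt; evaporated twice from toluene
Reagents that add atoms: oxalyl chloride, O=C(Cl)C(=O)Cl
Why: The same Vilsmeier-type chloride formation, routine for the analogous chromone-3-carboxylic acids, gives the acyl electrophile needed for chromium.

Step 8
Reactants: 12 benzyl alcohol; 13 trichloroethylene
Product: 16 benzyl ethynyl ether, via dichlorovinyl ether 14 (not isolated), via lithium benzyloxyacetylide 15 (not isolated)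
Conditions: KH, THF, 0 °C; 13, −50 °C to rt; n-BuLi (2.4 equiv), −78 to −40 °C; H2O, −78 °C; cold pentane extraction, kept as a solution at −20 °C
Reagents that add atoms: none
Why: The trichloroethylene route to ynol ethers, in which the alkoxide substitutes 13 by elimination-addition to give 14, n-BuLi brings about dehydrochlorination and Cl/Li exchange to acetylide 15, and cold protonation gives the terminal alkyne.

Step 9
Reactants: 11 6-[3,5-bis(benzyloxy)-4-methoxyphenyl]-4-oxo-4H-pyran-3-carbonyl chloride; 17 chromium hexacarbonyl, Cr(CO)6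
Product: 20 pentacarbonyl{[6-(3,5-bis(benzyloxy)-4-methoxyphenyl)-4-oxo-4H-pyran-3-yl](methoxy)methylidene}chromium, via disodium pentacarbonylchromate 18 (not isolated), via sodium acylchromate 19 (not isolated)
Conditions: Cr(CO)6, NaC10H8 (2.0 equiv), THF, −78 °C; 11 (1.0 equiv), −78 to 0 °C; solvent exchange; Me3OBF4 (1.0 equiv), CH2Cl2, 0 °C; rapid chromatography under Ar
Reagents that add atoms: trimethyloxonium tetrafluoroborate, C[O+](C)C.F[B-](F)(F)F
Why: Acid chloride variant of the Fischer carbene synthesis, in which the strongly nucleophilic dianion 18 substitutes the acyl chloride to give acylchromate 19 and Me3OBF4 methylates its anionic oxygen ahead of the neutral ring carbonyl, which avoids a 3-lithiopyranone that would expel the ring oxygen by anti β-elimination and could not coexist with the C4 carbonyl.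

Step 10
Reactants: 20 pentacarbonyl{[6-(3,5-bis(benzyloxy)-4-methoxyphenyl)-4-oxo-4H-pyran-3-yl](methoxy)methylidene}chromium; 16 benzyl ethynyl ether
Product: 22 7-(benzyloxy)-2-[3,5-bis(benzyloxy)-4-methoxyphenyl]-8-hydroxy-5-methoxychromen-4-one, via ring A Cr(CO)3 complex 21 (not isolated)
Conditions: 16 (2.5 equiv, in portions), degassed THF, 45 °C, Ar; then air, MeCN/CH2Cl2, rt
Reagents that add atoms: none
Why: Proposed new method: one CO leaves 20 (helped by the neighbouring C4 carbonyl oxygen, which can occupy the free site reversibly), 16 binds and its nucleophilic CH terminus joins the electrophilic carbene carbon (C5-C6), so that the oxygen-bearing alkyne carbon becomes a new donor-stabilised carbene centre that takes up a CO ligand to give a dienylketene (C7-C8). The ketene carbon then closes onto the pyranone C2-H carbon (C8-C8a) and the cyclohexadienone tautomerises to the phenol, held as Cr(CO)3 complex 21 until air releases 22. The closest known reaction types are the Dötz benzannulation of alkenyl(alkoxy)carbene complexes of zerovalent chromium with terminal alkynes and the thermal or photochemical closure of dienyl(alkoxy)carbene complexes to ortho-alkoxyphenols, but neither an alkene embedded in a 4-pyranone nor a terminal ynol ether has been shown in this role. Ring A, the only ring formed, closes by 6π electrocyclisation of the dienylketene in what is formally a [3+2+1] assembly, and no stereocentre is created. The one selectivity needed is regiochemical, CH next to C5 and C-OBn next to C8, and the steric rule for terminal alkynes and the polarisation of the ynol ether both point that way, while the C8a-H carbon is the only terminus within reach of the ketene for a six-membered closure. The bath stays at or below 45 °C and 16 is fed in portions because benzyl alkynyl ethers start to rearrange sigmatropically near 60 °C.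

Step 11
Reactants: 22 7-(benzyloxy)-2-[3,5-bis(benzyloxy)-4-methoxyphenyl]-8-hydroxy-5-methoxychromen-4-one
Product: 23 7-(benzyloxy)-2-[3,5-bis(benzyloxy)-4-methoxyphenyl]-5,8-dimethoxychromen-4-one
Conditions: MeI, K2CO3, DMF, rt to 40 °C
Reagents that add atoms: iodomethane, CI
Why: Williamson methylation of the only free hydroxyl group in 22 fixes the C8 methyl ether, and the benzyl group at O7 cannot migrate under base.

Step 12
Reactants: 23 7-(benzyloxy)-2-[3,5-bis(benzyloxy)-4-methoxyphenyl]-5,8-dimethoxychromen-4-one
Product: 24 2-(3,5-dihydroxy-4-methoxyphenyl)-7-hydroxy-5,8-dimethoxychromen-4-one (CNP0218554.0)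
Conditions: H2 (1 atm), 10% Pd/C, THF/MeOH, rt
Reagents that add atoms: none
Why: Catalytic hydrogenolysis cleaves the three benzylic C-O bonds at 1 atm, while aryl methyl ethers and the conjugated C2=C3 bond of the flavone are not reduced under these conditions.

Compound list
1 | 3,5-dihydroxy-4-methoxybenzoic acid | COc1c(O)cc(C(=O)O)cc1O | starting material
2 | benzyl 3,5-bis(benzyloxy)-4-methoxybenzoate | COc1c(OCc2ccccc2)cc(C(=O)OCc2ccccc2)cc1OCc1ccccc1 | intermediate
3 | 3,5-bis(benzyloxy)-4-methoxybenzoic acid | COc1c(OCc2ccccc2)cc(C(=O)O)cc1OCc1ccccc1 | intermediate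
4 | 3,5-bis(benzyloxy)-4-methoxybenzoyl chloride | COc1c(OCc2ccccc2)cc(C(=O)Cl)cc1OCc1ccccc1 | intermediate
5 | tert-butyl acetoacetate | CC(=O)CC(=O)OC(C)(C)C | starting material
6 | N,N-dimethylformamide dimethyl acetal | COC(OC)N(C)C | starting material
7 | tert-butyl 2-[(dimethylamino)methylidene]-3-oxobutanoate | CC(=O)C(=CN(C)C)C(=O)OC(C)(C)C | intermediate
8 | tert-butyl 5-[3,5-bis(benzyloxy)-4-methoxyphenyl]-2-[(dimethylamino)methylidene]-3,5-dioxopentanoate | CN(C)C=C(C(=O)OC(C)(C)C)C(=O)CC(=O)c1cc(OCc2ccccc2)c(OC)c(OCc2ccccc2)c1 | intermediate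
9 | tert-butyl 6-[3,5-bis(benzyloxy)-4-methoxyphenyl]-4-oxo-4H-pyran-3-carboxylate | CC(C)(C)OC(=O)c1coc(-c2cc(OCc3ccccc3)c(OC)c(OCc3ccccc3)c2)cc1=O | intermediate
10 | 6-[3,5-bis(benzyloxy)-4-methoxyphenyl]-4-oxo-4H-pyran-3-carboxylic acid | O=C(O)c1coc(-c2cc(OCc3ccccc3)c(OC)c(OCc3ccccc3)c2)cc1=O | intermediate
11 | 6-[3,5-bis(benzyloxy)-4-methoxyphenyl]-4-oxo-4H-pyran-3-carbonyl chloride | O=C(Cl)c1coc(-c2cc(OCc3ccccc3)c(OC)c(OCc3ccccc3)c2)cc1=O | intermediate
12 | benzyl alcohol | OCc1ccccc1 | starting material
13 | trichloroethylene | ClC=C(Cl)Cl | starting material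
14 | benzyl (E)-1,2-dichlorovinyl ether | Cl/C=C(/Cl)OCc1ccccc1 | intermediate
15 | lithium benzyloxyacetylide | [Li]C#COCc1ccccc1 | intermediate
16 | benzyl ethynyl ether | C#COCc1ccccc1 | intermediate
17 | chromium hexacarbonyl, Cr(CO)6 | O=C=[Cr](=C=O)(=C=O)(=C=O)(=C=O)=C=O | starting material
18 | disodium pentacarbonylchromate, Na2Cr(CO)5 | [Na+].[Na+].O=C=[Cr-2](=C=O)(=C=O)(=C=O)=C=O | intermediate
19 | sodium pentacarbonyl{[6-(3,5-bis(benzyloxy)-4-methoxyphenyl)-4-oxo-4H-pyran-3-yl]carbonyl}chromate | [Na+].O=C(c1coc(-c2cc(OCc3ccccc3)c(OC)c(OCc3ccccc3)c2)cc1=O)[Cr-](=C=O)(=C=O)(=C=O)(=C=O)=C=O | intermediate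
20 | pentacarbonyl{[6-(3,5-bis(benzyloxy)-4-methoxyphenyl)-4-oxo-4H-pyran-3-yl](methoxy)methylidene}chromium | COC(=[Cr](=C=O)(=C=O)(=C=O)(=C=O)=C=O)c1coc(-c2cc(OCc3ccccc3)c(OC)c(OCc3ccccc3)c2)cc1=O | intermediate
21 | tricarbonylchromium complex of 22, Cr(CO)3 bound η6 to ring A (the η6 bond is written as a dot) | COc1cc(OCc2ccccc2)c(O)c2oc(-c3cc(OCc4ccccc4)c(OC)c(OCc4ccccc4)c3)cc(=O)c12.O=C=[Cr](=C=O)=C=O | intermediate
22 | 7-(benzyloxy)-2-[3,5-bis(benzyloxy)-4-methoxyphenyl]-8-hydroxy-5-methoxychromen-4-one | COc1cc(OCc2ccccc2)c(O)c2oc(-c3cc(OCc4ccccc4)c(OC)c(OCc4ccccc4)c3)cc(=O)c12 | intermediate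
23 | 7-(benzyloxy)-2-[3,5-bis(benzyloxy)-4-methoxyphenyl]-5,8-dimethoxychromen-4-one | COc1cc(OCc2ccccc2)c(OC)c2oc(-c3cc(OCc4ccccc4)c(OC)c(OCc4ccccc4)c3)cc(=O)c12 | intermediate
24 | 2-(3,5-dihydroxy-4-methoxyphenyl)-7-hydroxy-5,8-dimethoxychromen-4-one | COc1c(O)cc(-c2cc(=O)c3c(OC)cc(O)c(OC)c3o2)cc1O | target

Total step count: 12.
Longest linear sequence: 10 (steps 1, 2, 3, 5, 6, 7, 9, 10, 11, 12). Steps 4 and 8 are side branches.

Steps most likely to fail

**Step 10 (ring A benzannulation).**
- The oxygen-stabilised dienylcarbene formed on insertion may stall before CO migration or collapse to five-membered rings.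
- The ynol ether may add to C2 of the activated pyranone.
- The ynol ether may be used up by its own sigmatropic rearrangement or by chromium-induced oligomerisation.

The fallback uses known flavone chemistry only. Ring A is bought and ring C is closed last; it sets out from acid chloride 4 and comes back at 23. Commercial 1-(2,4-dihydroxy-6-methoxyphenyl)ethanone is benzylated at its non-chelated 4-hydroxyl (BnBr, K2CO3, acetone) to 1-[4-(benzyloxy)-2-hydroxy-6-methoxyphenyl]ethanone F1. The dianion of F1 (LiN(SiMe3)2, THF, −78 °C) is C-acylated with 4, the direct form of the Baker-Venkataraman sequence, to 1-[4-(benzyloxy)-2-hydroxy-6-methoxyphenyl]-3-[3,5-bis(benzyloxy)-4-methoxyphenyl]propane-1,3-dione F2. Catalytic p-TsOH in hot toluene cyclodehydrates F2 to 7-(benzyloxy)-2-[3,5-bis(benzyloxy)-4-methoxyphenyl]-5-methoxychromen-4-one F3. I2 with CF3CO2Ag in CH2Cl2 iodinates the 5,7-dialkoxy ring at C8 to 7-(benzyloxy)-2-[3,5-bis(benzyloxy)-4-methoxyphenyl]-8-iodo-5-methoxychromen-4-one F4. Ullmann-type methoxylation (NaOMe, CuBr, DMF/MeOH, 110 °C) then gives 23.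

**Step 9 (carbene complex).**
- Electron transfer from the strongly reducing chromate dianion to the electron-poor acylpyranone may take the place of substitution at the acyl chloride.
- The dianion may attack C2 and open the ring.
- The oxonium salt may also methylate the ring carbonyl.

The fallback reverses the polarity, with a nucleophilic pyranone and an electrophilic chromium carbonyl. It sets out from acid 10 and comes back at 20. Hunsdiecker-type ipso-iododecarboxylation (N-iodosuccinimide, LiOAc cat., MeCN/H2O), directed to C3 by the ring oxygen, gives 2-[3,5-bis(benzyloxy)-4-methoxyphenyl]-5-iodo-4H-pyran-4-one F5. LiCl-assisted zinc insertion (Zn dust, LiCl, THF, rt) gives {6-[3,5-bis(benzyloxy)-4-methoxyphenyl]-4-oxo-4H-pyran-3-yl}zinc iodide F6, a carbon nucleophile covalent enough to tolerate the ring carbonyl and to hold on to the ring oxygen. Irradiation of 17 in THF gives pentacarbonyl(tetrahydrofuran)chromium F7. F6 and F7 under CO (1 atm) should give the iodozinc acylpentacarbonylchromate F8. This route is known for functionalised diorganozincs and is stretched here to an alkenylzinc halide. Me3OBF4 methylates F8 to 20.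

**Step 8 (ynol ether).**
- n-BuLi may metalate the benzylic position and trigger a Wittig-type rearrangement.
- The terminal ynol ether may be lost by hydration or thermal rearrangement during isolation.

The fallback avoids alkyllithium and stays below −30 °C. It sets out from benzyl alcohol 12 and comes back at 16. Acid-catalysed transacetalisation of chloroacetaldehyde dimethyl acetal with 12 (p-TsOH cat., methanol distilled off) gives chloroacetaldehyde dibenzyl acetal F9. NaNH2 (3 equiv) in liquid NH3 at −33 °C removes benzyl alcohol and HCl, the classical haloacetal route to alkoxyacetylenes, and leaves sodium benzyloxyacetylide F10. Cold aqueous NH4Cl protonates F10 to 16.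

Further compounds
F1 | step 10 | 1-[4-(benzyloxy)-2-hydroxy-6-methoxyphenyl]ethanone | CC(=O)c1c(O)cc(OCc2ccccc2)cc1OC
F2 | step 10 | 1-[4-(benzyloxy)-2-hydroxy-6-methoxyphenyl]-3-[3,5-bis(benzyloxy)-4-methoxyphenyl]propane-1,3-dione | COc1cc(OCc2ccccc2)cc(O)c1C(=O)CC(=O)c1cc(OCc2ccccc2)c(OC)c(OCc2ccccc2)c1
F3 | step 10 | 7-(benzyloxy)-2-[3,5-bis(benzyloxy)-4-methoxyphenyl]-5-methoxychromen-4-one | COc1cc(OCc2ccccc2)cc2oc(-c3cc(OCc4ccccc4)c(OC)c(OCc4ccccc4)c3)cc(=O)c12
F4 | step 10 | 7-(benzyloxy)-2-[3,5-bis(benzyloxy)-4-methoxyphenyl]-8-iodo-5-methoxychromen-4-one | COc1cc(OCc2ccccc2)c(I)c2oc(-c3cc(OCc4ccccc4)c(OC)c(OCc4ccccc4)c3)cc(=O)c12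
F5 | step 9 | 2-[3,5-bis(benzyloxy)-4-methoxyphenyl]-5-iodo-4H-pyran-4-one | COc1c(OCc2ccccc2)cc(-c2cc(=O)c(I)co2)cc1OCc1ccccc1
F6 | step 9 | {6-[3,5-bis(benzyloxy)-4-methoxyphenyl]-4-oxo-4H-pyran-3-yl}zinc iodide | COc1c(OCc2ccccc2)cc(-c2cc(=O)c([Zn]I)co2)cc1OCc1ccccc1
F7 | step 9 | pentacarbonyl(tetrahydrofuran)chromium | O=C=[Cr-](=C=O)(=C=O)(=C=O)(=C=O)[O+]1CCCC1
F8 | step 9 | iodozinc acylpentacarbonylchromate | I[Zn+].O=C(c1coc(-c2cc(OCc3ccccc3)c(OC)c(OCc3ccccc3)c2)cc1=O)[Cr-](=C=O)(=C=O)(=C=O)(=C=O)=C=O
F9 | step 8 | chloroacetaldehyde dibenzyl acetal | ClCC(OCc1ccccc1)OCc1ccccc1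
F10 | step 8 | sodium benzyloxyacetylide | [Na]C#COCc1ccccc1
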